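**Retrosynthetic overview**

1. The target (lindenane numbering, primes for the second half) is a C2-symmetric head-to-head dimer whose halves meet in the cyclobutane C8–C9–C9'–C8'. The strategy rests on cutting this ring at C8–C9 and C8'–C9': C8' becomes a ketene carbonyl carbon, C8 the ketene α-carbon inside the finished butenolide (O–C8–C7=C11–C12=O), and C9=C9' an E-alkene held to C8 by the tether C7–C6–C5–C10.
2. After the key step, the C8' cyclobutanone carbonyl, the 2-butynyl arm (C6'–C7'≡C11'–C13') and CO are joined in a carbonylative [2+2+1] that closes the second six-membered ring and the second butenolide. The two exocyclic methylenes (C4, C4'), carried as OTBS groups, come last.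
3. The ketene precursor is a butenolide acid built on the propargyl arm of the coupled E-alkene (ynoate, β-keto ester, α-chloride, 2-bromopropanoate, intramolecular Wittig). C9=C9' comes from a Julia–Kocienski union of a sulfone and an aldehyde.
4. Both halves come from one bicyclo[3.1.0]hexane alcohol made from 3-methylcyclopent-2-en-1-one: asymmetric conjugate addition (C10), enolate alkylation (C5), dehydrogenation, 1,2-reduction, hydroxyl-directed cyclopropanation (C1–C2–C3).
5. Ring order: cyclopentane (starting material), cyclopropane, first butenolide, cyclobutanone together with the first six-membered carbocycle (key step), second six-membered carbocycle together with the second butenolide.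

Key step: step 22

Remark 1 (convention): β is the face of the C10 methyl (C14); in both halves the cyclopropane CH2 (C2), the C5 arm (C6) and C14 are β, and H1, H3, H5 and C9 are α.
Remark 2 (chemistry): C4 and C4' stay as TBS ethers until the end, because an exocyclic C4=C15 alkene, 1,1-disubstituted and only three atoms from the ketene α-carbon, would be expected to capture the ketene before the hindered C9=C9' alkene does.
Remark 3 (assumption): C8 in 31 and 33–37 and the CHBr/CHP centre in 33 and 34 are carried as epimer mixtures; all of them become sp2 before or in the key step.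

**Route**

Step 1
Reactants: 1 3-methylcyclopent-2-en-1-one; 2 ethynyl(trimethyl)silane
Product: 5 (S)-trimethyl{[3-methyl-3-(1-trimethylsilylvinyl)cyclopent-1-en-1-yl]oxy}silane, via vinylalane 3 (not isolated), via aluminium enolate 4 (not isolated)
Conditions: 2, iBu2AlH, hexane/THF, 55 °C; then 1, Cu(OTf)2 (5 mol %), [Ag(NHC*)]2 (2.5 mol %; NHC* = chiral sulfonate-bearing imidazolin-2-ylidene), THF, −78 °C; then Me3SiOTf, −78 → 0 °C
Reagents that add atoms: trimethylsilyl trifluoromethanesulfonate, C[Si](C)(C)OS(=O)(=O)C(F)(F)F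
Why: Regioselective hydroalumination places aluminium geminal to silicon, and the copper–NHC-catalysed enantioselective conjugate addition of this vinylalane to the β-methyl enone (a known route to vinyl-bearing quaternary centres on cyclopentanones) sets C10 under catalyst control, the ligand enantiomer being chosen for the (S) centre, before the regiodefined aluminium enolate is O-silylated.

Step 2
Reactants: 5 (S)-enol silane; 6 3-bromo-1-(trimethylsilyl)prop-1-yne
Product: 8 3-methyl-2-[3-(trimethylsilyl)prop-2-ynyl]-3-[1-(trimethylsilyl)vinyl]cyclopentan-1-one (arm cis to methyl), via lithium enolate 7 (not isolated)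
Conditions: MeLi, THF, 0 °C; then 6, DMPU, −78 → 0 °C
Reagents that add atoms: none
Why: MeLi cleaves the enol silane to the regiodefined lithium enolate, whose C-alkylation by the propargylic bromide (SN2) occurs anti to the bulky 1-silylvinyl group on the neighbouring quaternary carbon, so the new C5 centre carries its arm cis to the C10 methyl.

Step 3
Reactants: 8 bis-silyl ketone
Product: 9 3-methyl-2-[3-(trimethylsilyl)prop-2-ynyl]-3-vinylcyclopentan-1-one (arm cis to methyl)
Conditions: CF3CO2H, CH2Cl2, 22 °C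
Reagents that add atoms: none
Why: Acid-mediated protodesilylation of the 1-silylvinyl group (known for such conjugate-addition products) frees the vinyl group, while the alkynylsilane and the ketone are inert to CF3CO2H at room temperature.

Step 4
Reactants: 9 vinyl ketone
Product: 11 4-methyl-5-[3-(trimethylsilyl)prop-2-ynyl]-4-vinylcyclopent-2-en-1-one (arm cis to methyl), via lithium enolate 10 (not isolated)
Conditions: LiN(iPr)2 (LDA), THF, −78 °C; then N-tert-butylbenzenesulfinimidoyl chloride, −78 °C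
Reagents that add atoms: none
Why: Mukaiyama dehydrogenation: the kinetic enolate forms at the C3 methylene, and sulfenylation by the sulfinimidoyl chloride followed by spontaneous syn-elimination gives the C3=C1 enone, the quaternary C10 excluding any other ring regiochemistry.

Step 5
Reactants: 11 enone
Product: 12 4-methyl-5-[3-(trimethylsilyl)prop-2-ynyl]-4-vinylcyclopent-2-en-1-ol (OH, arm and methyl all β)
Conditions: NaBH4, CeCl3·7H2O, MeOH, −78 °C
Reagents that add atoms: none
Why: Luche 1,2-reduction: hydride should add to the carbonyl from the α face, away from the adjacent C5 arm and the C10 methyl, giving the 4β-alcohol cis to the arm that the next step needs.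

Step 6
Reactants: 12 allylic alcohol
Product: 13 4-methyl-3-[3-(trimethylsilyl)prop-2-ynyl]-4-vinylbicyclo[3.1.0]hexan-2-ol (OH, cyclopropane CH2, arm and methyl β; vinyl α)
Conditions: Et2Zn, CH2I2, CH2Cl2, 0 °C
Reagents that add atoms: diiodomethane, ICI
Why: Hydroxyl-directed Simmons–Smith (Furukawa) cyclopropanation: the zinc alkoxide delivers CH2 to the β face of the allylic C1=C3 alkene, setting C1 and C3 syn to the hydroxyl, while the undirected, neopentyl-type vinyl group reacts far more slowly.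

Step 7
Reactants: 13 cyclopropyl carbinol
Product: 14 tert-butyldimethylsilyl ether of 13
Conditions: tBuMe2SiOTf, 2,6-lutidine, CH2Cl2, −78 → 0 °C
Reagents that add atoms: tert-butyldimethylsilyl trifluoromethanesulfonate, CC(C)(C)[Si](C)(C)OS(=O)(=O)C(F)(F)F
Why: Silylation of the hindered secondary alcohol with the silyl triflate masks C4 (later the exocyclic methylene) through all basic, oxidative and cycloaddition steps.

Step 8
Reactants: 14 silyl ether
Product: 16 C9 alcohol [2β-silyloxy-4α-hydroxymethyl-4β-methyl-3β-(3-trimethylsilylprop-2-ynyl)bicyclo[3.1.0]hexane], via aldehyde 15 (not isolated)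
Conditions: O3, CH2Cl2/MeOH, −78 °C; then NaBH4, −78 → 0 °C
Reagents that add atoms: ozone, [O-][O+]=O
Why: Ozonolysis of the only alkene (the alkynylsilane is far less reactive towards ozone) with reductive work-up turns the vinyl group into the C9 hydroxymethyl group without touching the quaternary C10.

Step 9
Reactants: 16 C9 alcohol; 17 1-phenyl-1H-tetrazole-5-thiol
Product: 18 C9 1-phenyl-1H-tetrazol-5-yl sulfide
Conditions: PPh3, diisopropyl azodicarboxylate, THF, 0 → 40 °C
Reagents that add atoms: none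
Why: Mitsunobu thioetherification with the acidic tetrazole thiol forms the C9–S bond at the neopentyl primary carbon (SN2 on the alkoxyphosphonium ion; no stereocentre involved).

Step 10
Reactants: 18 sulfide
Product: 19 C9 1-phenyl-1H-tetrazol-5-yl sulfone (sulfone half, propargylsilane arm)
Conditions: (NH4)6Mo7O24·4H2O (10 mol %), 30% aq. H2O2, EtOH, 0 °C → rt
Reagents that add atoms: hydrogen peroxide, OO
Why: Molybdate-catalysed oxidation with H2O2 takes the sulfide to the sulfone without affecting the silyl ether, the alkyne or the cyclopropane.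

Step 11
Reactants: 16 C9 alcohol
Product: 20 C9' alcohol with prop-2-ynyl arm (terminal alkyne)
Conditions: K2CO3, MeOH, rt
Reagents that add atoms: none
Why: Carbonate-catalysed methanolysis of the alkynyl C–Si bond frees the terminal alkyne while the TBS ether is stable.

Step 12
Reactants: 20 terminal alkyne alcohol
Product: 22 C9' alcohol with but-2-ynyl arm, via dilithium alkoxide acetylide 21 (not isolated)
Conditions: n-BuLi (2.1 equiv), THF, −78 °C; MeI (1.05 equiv), −78 → 0 °C
Reagents that add atoms: iodomethane, CI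
Why: Double deprotonation gives the alkoxide–acetylide, and the far more nucleophilic acetylide carbon is methylated by one equivalent of MeI (SN2), giving the 2-butynyl arm.

Step 13
Reactants: 22 but-2-ynyl alcohol
Product: 23 C9' aldehyde with but-2-ynyl arm (aldehyde half)
Conditions: Dess–Martin periodinane, NaHCO3, CH2Cl2, 0 °C → rt
Reagents that add atoms: none
Why: Dess–Martin oxidation gives the C9' aldehyde, which cannot enolise because C10' is quaternary.

Step 14
Reactants: 19 sulfone; 23 aldehyde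
Product: 25 (E)-C9=C9' alkene joining the two halves (bis-TBS ether; trimethylsilylpropargyl arm on C5 and but-2-ynyl arm on C5'), via potassium sulfonyl carbanion 24 (not isolated)
Conditions: 19, KN(SiMe3)2 (KHMDS), DME, −78 °C; then 23, −78 °C → rt
Reagents that add atoms: none
Why: Julia–Kocienski olefination: addition of the metalated tetrazolyl sulfone to the aldehyde, Smiles rearrangement and loss of SO2 and tetrazolate give the C9=C9' alkene, for which only the E geometry can accommodate two tert-alkyl substituents.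

Step 15
Reactants: 25 E-alkene
Product: 26 E-alkene with prop-2-ynyl arm on C5 (terminal alkyne)
Conditions: K2CO3, MeOH/THF, rt
Reagents that add atoms: none
Why: Carbonate-catalysed methanolysis removes the alkynyl silyl group only; both TBS ethers and the 2-butynyl group are unaffected.

Step 16
Reactants: 26 terminal alkyne
Product: 28 methyl 2-ynoate (C6–C7≡C8–CO2Me), via lithium acetylide 27 (not isolated)
Conditions: n-BuLi, THF, −78 °C; ClCO2Me, −78 → 0 °C
Reagents that add atoms: methyl chloroformate, COC(Cl)=O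
Why: Acylation of the lithium acetylide with the chloroformate installs C8' as the ester carbon of a 2-ynoate.

Step 17
Reactants: 28 ynoate
Product: 30 β-keto ester (C6–C7(=O)–C8H2–CO2Me), via enamino ester 29 (not isolated)
Conditions: pyrrolidine, MeOH, rt; then aq. AcOH, THF, 40 °C
Reagents that add atoms: water, O
Why: Conjugate addition of pyrrolidine to the ynoate places nitrogen on C7, and mild acidic hydrolysis of the enamino ester gives the β-keto ester with the carbonyl at C7 (the unactivated 2-butynyl alkyne does not react).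

Step 18
Reactants: 30 β-keto ester
Product: 31 2-chloro-3-oxo ester (Cl on C8, both epimers)
Conditions: N-chlorosuccinimide, Mg(ClO4)2 (10 mol %), EtOAc, rt
Reagents that add atoms: N-chlorosuccinimide, O=C1CCC(=O)N1Cl
Why: Electrophilic α-chlorination of the magnesium-bound β-keto ester enol by N-chlorosuccinimide occurs only at the doubly activated C8, giving both C8 epimers, which is inconsequential.

Step 19
Reactants: 31 chloride; 32 2-bromopropanoic acid (racemic)
Product: 33 2-(2-bromopropanoyloxy)-3-oxo ester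
Conditions: 32, Cs2CO3, DMF, 0 °C → rt
Reagents that add atoms: none
Why: SN2 displacement of the doubly activated C8 chloride by the cesium carboxylate forms the C8–O bond of the future lactone.

Step 20
Reactants: 33 bromo ester
Product: 35 butenolide methyl ester [methyl 4-methyl-5-oxo-3-(C6-methylene)-2,5-dihydrofuran-2-carboxylate], via phosphonium bromide 34 (not isolated)
Conditions: PPh3, MeCN, 60 °C; then Et3N, rt → 60 °C
Reagents that add atoms: none
Why: Triphenylphosphine displaces the secondary bromide and Et3N then forms the neutral ester-stabilised ylide, which closes the butenolide by intramolecular Wittig reaction on the C7 ketone (C7=C11); a neutral ylide is used because a phosphonate carbanion would simply be quenched by the much more acidic C8–H.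

Step 21
Reactants: 35 butenolide ester
Product: 36 butenolide carboxylic acid (CO2H on C8)
Conditions: Me3SnOH, ClCH2CH2Cl, 70 °C; 5% aq. HCl wash
Reagents that add atoms: trimethyltin hydroxide, C[Sn](C)(C)O
Why: Me3SnOH cleaves the activated methyl ester under nearly neutral conditions, under which the butenolide is not opened and the acidic C8–H is not fully deprotonated.

Step 22
Reactants: 36 butenolide carboxylic acid
Product: 39 cyclobutanone (C8'=O; bis-TBS ether; but-2-ynyl arm on C5'), via acid chloride 37 (not isolated), via ketene 38 (not isolated)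
Conditions: 1-chloro-N,N,2-trimethylprop-1-en-1-amine, CH2Cl2, 0 °C → rt; then slow addition to Et3N in toluene, 110 °C (0.002 M)
Reagents that add atoms: none
Why: Et3N removes the acidic C8–H of acid chloride 37 (an aromatic 2-oxidofuran results) and loss of chloride gives the alkoxy(vinyl)ketene 38, which adds to the C9=C9' alkene in a concerted but asynchronous [π2s+π2a] step in which the electrophilic C8' bonds to the distal C9' and C8 to C9; the closest known reaction is the intramolecular [2+2] cycloaddition of oxygen-substituted ketenes with tethered alkenes that gives bicyclo[4.2.0]octan-7-ones. The cyclobutanone closes by the two new bonds, and the six-membered ring C5–C6–C7–C8–C9–C10 closes through C8–C9 in the fused (not bridged) mode, the only one the four-atom tether C7–C6–C5–C10 allows without a seven-membered ring. C9 and C9' should come out trans because the E-alkene reacts suprafacially, and C8 is fixed by the necessarily cis fusion of the four- and six-membered rings. The configuration of C8 and C9 relative to C10 should follow from a half-chair tether with the C10 methyl axial: addition to the α face of C9 leaves only the lactone oxygen 1,3-diaxial to C14, whereas the β face would force the C8=C8'=O unit over the methyl group. The step needs chemoselectivity for C9=C9', secured by carrying C4 and C4' as silyl ethers (no 1,1-disubstituted alkene near the ketene) and by the poor ketenophilicity of the 2-butynyl group, and it needs high dilution with slow addition to suppress ketene dimerisation.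

Step 23
Reactants: 39 cyclobutanone
Product: 40 bis-TBS ether of the 4β,4'β-dihydroxy dilactone (both butenolides and both six-membered rings in place)
Conditions: Ru3(CO)12 (5 mol %), CO (10 atm), toluene, 160 °C
Reagents that add atoms: carbon monoxide, [C-]#[O+]
Why: Proposed new method: a zerovalent ruthenium carbonyl fragment should couple the alkyne and the strained, aldehyde-like cyclobutanone C=O oxidatively to an oxaruthenacyclopentene (C7'–C8' bond, the four-atom tether C9'–C10'–C5'–C6' forcing C7' onto the face of C8' syn to C10' and so setting C8' with cis ring fusion), CO then inserts at C11' and reductive elimination of the acyl–O bond closes the butenolide, the closest known reactions being the Ru3(CO)12-catalysed cyclocarbonylation (hetero-Pauson–Khand reaction) of yne-aldehydes to bicyclic butenolides and of allenyl ketones to α-methylene-γ-butyrolactones; the oxygen stays metal-bound throughout, so no free C8' alkoxide that could open the cyclobutane by retro-aldol cleavage is formed.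

Step 24
Reactants: 40 bis-TBS ether
Product: 41 4β,4'β-diol
Conditions: Bu4NF/AcOH (1:1), THF, rt → 45 °C
Reagents that add atoms: none
Why: Acetic acid-buffered fluoride removes both silyl groups without generating hydroxide, which could open the lactones.

Step 25
Reactants: 41 diol
Product: 42 4,4'-diketone
Conditions: Dess–Martin periodinane, NaHCO3, CH2Cl2, rt
Reagents that add atoms: none
Why: Dess–Martin oxidation of both cyclopropyl carbinols gives the two ketones and erases the auxiliary carbinol stereocentres.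

Step 26
Reactants: 42 diketone
Product: 43 CNP0265879.1 (target)
Conditions: Ph3PCH3Br, KOtBu (slight deficit), THF, 0 °C → rt
Reagents that add atoms: methyltriphenylphosphonium bromide, C[P+](c1ccccc1)(c1ccccc1)c1ccccc1.[Br-]
Why: Double Wittig methylenation of the two cyclopropyl ketones installs both exocyclic methylenes; the lactones have no acidic γ-hydrogen and should not be attacked by the ylide at this temperature, and no stereocentre is formed.

**Compound list**

1 | 3-methylcyclopent-2-en-1-one | CC1=CC(=O)CC1 | starting material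
2 | ethynyl(trimethyl)silane | C#C[Si](C)(C)C | starting material
3 | diisobutyl[1-(trimethylsilyl)vinyl]aluminium (not isolated) | C=C([Si](C)(C)C)[Al](CC(C)C)CC(C)C | intermediate
4 | diisobutylaluminium enolate of the conjugate adduct (not isolated) | CC(C)C[Al](CC(C)C)OC1=C[C@@](C)(C(=C)[Si](C)(C)C)CC1 | intermediate
5 | (S)-trimethyl{[3-methyl-3-(1-trimethylsilylvinyl)cyclopent-1-en-1-yl]oxy}silane | C[Si](C)(C)OC1=C[C@@](C)(C(=C)[Si](C)(C)C)CC1 | intermediate
6 | 3-bromo-1-(trimethylsilyl)prop-1-yne | C[Si](C)(C)C#CCBr | starting material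
7 | lithium enolate from 5 (not isolated) | [Li]OC1=C[C@@](C)(C(=C)[Si](C)(C)C)CC1 | intermediate
8 | 3-methyl-2-[3-(trimethylsilyl)prop-2-ynyl]-3-[1-(trimethylsilyl)vinyl]cyclopentan-1-one | O=C1CC[C@@](C(=C)[Si](C)(C)C)(C)[C@H]1CC#C[Si](C)(C)C | intermediate
9 | 3-methyl-2-[3-(trimethylsilyl)prop-2-ynyl]-3-vinylcyclopentan-1-one | O=C1CC[C@@](C=C)(C)[C@H]1CC#C[Si](C)(C)C | intermediate
10 | kinetic lithium enolate of 9 (not isolated) | [Li]OC1=CC[C@@](C=C)(C)[C@H]1CC#C[Si](C)(C)C | intermediate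
11 | 4-methyl-5-[3-(trimethylsilyl)prop-2-ynyl]-4-vinylcyclopent-2-en-1-one | O=C1C=C[C@@](C=C)(C)[C@H]1CC#C[Si](C)(C)C | intermediate
12 | 4-methyl-5-[3-(trimethylsilyl)prop-2-ynyl]-4-vinylcyclopent-2-en-1-ol (OH β) | O[C@H]1C=C[C@@](C=C)(C)[C@H]1CC#C[Si](C)(C)C | intermediate
13 | 4-methyl-3-[3-(trimethylsilyl)prop-2-ynyl]-4-vinylbicyclo[3.1.0]hexan-2-ol | O[C@H]1[C@H]2C[C@H]2[C@@](C=C)(C)[C@H]1CC#C[Si](C)(C)C | intermediate
14 | TBS ether of 13 | CC(C)(C)[Si](C)(C)O[C@H]1[C@H]2C[C@H]2[C@@](C=C)(C)[C@H]1CC#C[Si](C)(C)C | intermediate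
15 | C9 aldehyde from ozonolysis of 14 (not isolated) | CC(C)(C)[Si](C)(C)O[C@H]1[C@H]2C[C@H]2[C@@](C=O)(C)[C@H]1CC#C[Si](C)(C)C | intermediate
16 | C9 alcohol (hydroxymethyl on C10), trimethylsilylpropargyl arm | CC(C)(C)[Si](C)(C)O[C@H]1[C@H]2C[C@H]2[C@@](CO)(C)[C@H]1CC#C[Si](C)(C)C | intermediate
17 | 1-phenyl-1H-tetrazole-5-thiol | Sc1nnnn1-c1ccccc1 | starting material
18 | C9 1-phenyl-1H-tetrazol-5-yl sulfide | CC(C)(C)[Si](C)(C)O[C@H]1[C@H]2C[C@H]2[C@@](CSc3nnnn3-c3ccccc3)(C)[C@H]1CC#C[Si](C)(C)C | intermediate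
19 | C9 1-phenyl-1H-tetrazol-5-yl sulfone | CC(C)(C)[Si](C)(C)O[C@H]1[C@H]2C[C@H]2[C@@](CS(=O)(=O)c3nnnn3-c3ccccc3)(C)[C@H]1CC#C[Si](C)(C)C | intermediate
20 | C9' alcohol with prop-2-ynyl arm | CC(C)(C)[Si](C)(C)O[C@H]1[C@H]2C[C@H]2[C@@](CO)(C)[C@H]1CC#C | intermediate
21 | dilithium alkoxide acetylide of 20 (not isolated) | CC(C)(C)[Si](C)(C)O[C@H]1[C@H]2C[C@H]2[C@@](CO[Li])(C)[C@H]1CC#C[Li] | intermediate
22 | C9' alcohol with but-2-ynyl arm | CC(C)(C)[Si](C)(C)O[C@H]1[C@H]2C[C@H]2[C@@](CO)(C)[C@H]1CC#CC | intermediate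
23 | C9' aldehyde with but-2-ynyl arm | CC(C)(C)[Si](C)(C)O[C@H]1[C@H]2C[C@H]2[C@@](C=O)(C)[C@H]1CC#CC | intermediate
24 | potassium salt of the α-sulfonyl carbanion of 19 (not isolated) | CC(C)(C)[Si](C)(C)O[C@H]1[C@H]2C[C@H]2[C@@]([CH-]S(=O)(=O)c3nnnn3-c3ccccc3)(C)[C@H]1CC#C[Si](C)(C)C.[K+] | intermediate
25 | (E)-C9=C9' alkene, trimethylsilylpropargyl and but-2-ynyl arms | CC(C)(C)[Si](C)(C)O[C@H]1[C@H]2C[C@H]2[C@@](/C=C/[C@@]3(C)[C@@H]4C[C@@H]4[C@H](O[Si](C)(C)C(C)(C)C)[C@@H]3CC#CC)(C)[C@H]1CC#C[Si](C)(C)C | intermediate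
26 | E-alkene with terminal prop-2-ynyl arm on C5 | CC(C)(C)[Si](C)(C)O[C@H]1[C@H]2C[C@H]2[C@@](/C=C/[C@@]3(C)[C@@H]4C[C@@H]4[C@H](O[Si](C)(C)C(C)(C)C)[C@@H]3CC#CC)(C)[C@H]1CC#C | intermediate
27 | lithium acetylide of 26 (not isolated) | CC(C)(C)[Si](C)(C)O[C@H]1[C@H]2C[C@H]2[C@@](/C=C/[C@@]3(C)[C@@H]4C[C@@H]4[C@H](O[Si](C)(C)C(C)(C)C)[C@@H]3CC#CC)(C)[C@H]1CC#C[Li] | intermediate
28 | methyl 2-ynoate | CC(C)(C)[Si](C)(C)O[C@H]1[C@H]2C[C@H]2[C@@](/C=C/[C@@]3(C)[C@@H]4C[C@@H]4[C@H](O[Si](C)(C)C(C)(C)C)[C@@H]3CC#CC)(C)[C@H]1CC#CC(=O)OC | intermediate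
29 | (E)-3-(pyrrolidin-1-yl)enoate (not isolated) | CC(C)(C)[Si](C)(C)O[C@H]1[C@H]2C[C@H]2[C@@](/C=C/[C@@]3(C)[C@@H]4C[C@@H]4[C@H](O[Si](C)(C)C(C)(C)C)[C@@H]3CC#CC)(C)[C@H]1C\C(N5CCCC5)=C/C(=O)OC | intermediate
30 | β-keto ester | CC(C)(C)[Si](C)(C)O[C@H]1[C@H]2C[C@H]2[C@@](/C=C/[C@@]3(C)[C@@H]4C[C@@H]4[C@H](O[Si](C)(C)C(C)(C)C)[C@@H]3CC#CC)(C)[C@H]1CC(=O)CC(=O)OC | intermediate
31 | 2-chloro-3-oxo ester (C8 epimers) | CC(C)(C)[Si](C)(C)O[C@H]1[C@H]2C[C@H]2[C@@](/C=C/[C@@]3(C)[C@@H]4C[C@@H]4[C@H](O[Si](C)(C)C(C)(C)C)[C@@H]3CC#CC)(C)[C@H]1CC(=O)C(Cl)C(=O)OC | intermediate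
32 | 2-bromopropanoic acid | CC(Br)C(=O)O | starting material
33 | 2-(2-bromopropanoyloxy)-3-oxo ester | CC(C)(C)[Si](C)(C)O[C@H]1[C@H]2C[C@H]2[C@@](/C=C/[C@@]3(C)[C@@H]4C[C@@H]4[C@H](O[Si](C)(C)C(C)(C)C)[C@@H]3CC#CC)(C)[C@H]1CC(=O)C(OC(=O)C(C)Br)C(=O)OC | intermediate
34 | triphenylphosphonium bromide from 33 (not isolated) | CC(C)(C)[Si](C)(C)O[C@H]1[C@H]2C[C@H]2[C@@](/C=C/[C@@]3(C)[C@@H]4C[C@@H]4[C@H](O[Si](C)(C)C(C)(C)C)[C@@H]3CC#CC)(C)[C@H]1CC(=O)C(OC(=O)C(C)[P+](c5ccccc5)(c5ccccc5)c5ccccc5)C(=O)OC.[Br-] | intermediate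
35 | butenolide methyl ester | CC(C)(C)[Si](C)(C)O[C@H]1[C@H]2C[C@H]2[C@@](/C=C/[C@@]3(C)[C@@H]4C[C@@H]4[C@H](O[Si](C)(C)C(C)(C)C)[C@@H]3CC#CC)(C)[C@H]1CC1=C(C)C(=O)OC1C(=O)OC | intermediate
36 | butenolide carboxylic acid | CC(C)(C)[Si](C)(C)O[C@H]1[C@H]2C[C@H]2[C@@](/C=C/[C@@]3(C)[C@@H]4C[C@@H]4[C@H](O[Si](C)(C)C(C)(C)C)[C@@H]3CC#CC)(C)[C@H]1CC1=C(C)C(=O)OC1C(=O)O | intermediate
37 | butenolide acid chloride (not isolated) | CC(C)(C)[Si](C)(C)O[C@H]1[C@H]2C[C@H]2[C@@](/C=C/[C@@]3(C)[C@@H]4C[C@@H]4[C@H](O[Si](C)(C)C(C)(C)C)[C@@H]3CC#CC)(C)[C@H]1CC1=C(C)C(=O)OC1C(Cl)=O | intermediate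
38 | ketene, 5-(oxomethylidene)furan-2(5H)-one (key-step precursor, not isolated) | CC(C)(C)[Si](C)(C)O[C@H]1[C@H]2C[C@H]2[C@@](/C=C/[C@@]3(C)[C@@H]4C[C@@H]4[C@H](O[Si](C)(C)C(C)(C)C)[C@@H]3CC#CC)(C)[C@H]1CC1=C(C)C(=O)OC1=C=O | intermediate
39 | cyclobutanone (key-step product) | CC(C)(C)[Si](C)(C)O[C@H]1[C@H]2C[C@H]2[C@@]2(C)[C@H]1CC1=C(C)C(=O)O[C@]13[C@H]2[C@H](C3=O)[C@@]2(C)[C@@H]4C[C@@H]4[C@H](O[Si](C)(C)C(C)(C)C)[C@@H]2CC#CC | intermediate
40 | bis-TBS ether of the dihydroxy dilactone | CC(C)(C)[Si](C)(C)O[C@H]1[C@H]2C[C@H]2[C@@]2(C)[C@H]1CC1=C(C)C(=O)O[C@]13[C@H]2[C@H]1[C@@]2(C)[C@@H]4C[C@@H]4[C@H](O[Si](C)(C)C(C)(C)C)[C@@H]2CC2=C(C)C(=O)O[C@@]213 | intermediate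
41 | 4β,4'β-diol | O[C@H]1[C@H]2C[C@H]2[C@@]2(C)[C@H]1CC1=C(C)C(=O)O[C@]13[C@H]2[C@H]1[C@@]2(C)[C@@H]4C[C@@H]4[C@H](O)[C@@H]2CC2=C(C)C(=O)O[C@@]213 | intermediate
42 | 4,4'-diketone | O=C1[C@H]2C[C@H]2[C@@]2(C)[C@H]1CC1=C(C)C(=O)O[C@]13[C@H]2[C@H]1[C@@]2(C)[C@@H]4C[C@@H]4C(=O)[C@@H]2CC2=C(C)C(=O)O[C@@]213 | intermediate
43 | CNP0265879.1 | C=C1[C@H]2C[C@H]2[C@@]2(C)[C@H]1CC1=C(C)C(=O)O[C@]13[C@H]2[C@H]1[C@@]2(C)[C@@H]4C[C@@H]4C(=C)[C@@H]2CC2=C(C)C(=O)O[C@@]213 | target

**Step count and risk**

Total step count: 26. Longest linear sequence: 24 steps (steps 1–8, 11–13, 14–26).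

Steps most likely to fail:

1. Step 23 (carbonylative [2+2+1] on the cyclobutanone). The ketone carbonyl may fail to enter the oxidative cyclisation; the ruthenium may instead insert into a C–C bond of the strained cyclobutanone (ring opening or decarbonylation) or merely oligomerise the alkyne. The fallback uses known chemistry: the alkyne is exchanged for its allene isomer, for which Ru3(CO)12-catalysed cyclocarbonylation with ketones is an established reaction type. It sets out from 20 and comes back to the route at 40. Crabbé homologation of the terminal alkyne of 20 (CuI, paraformaldehyde, iPr2NH, dioxane, reflux) should give the buta-2,3-dienyl alcohol F1, Dess–Martin oxidation the aldehyde F2, and Julia–Kocienski reaction with metalated 19 the E-alkene F3. F3 would then pass through the chemistry of steps 15–22: K2CO3/MeOH to the terminal alkyne F4; n-BuLi then ClCO2Me to the ynoate F5; pyrrolidine then aqueous AcOH to the β-keto ester F6; N-chlorosuccinimide to the chloride F7; cesium 2-bromopropanoate to the bromo ester F8; PPh3 then Et3N to the butenolide ester F9; Me3SnOH to the acid F10; the chloroenamine reagent to the acid chloride F11; Et3N in hot toluene to the ketene F12, whose cycloaddition to C9=C9' gives the allenyl cyclobutanone F13 (here the remote allene is a possible competing ketenophile, disfavoured by the large ring it would need). Ru3(CO)12 (2 mol %), CO (20 atm), dioxane, 120 °C should convert F13 into the cis-fused α-methylene-γ-butyrolactone F14 (C8' bonded to the proximal allene carbon C7', CO on the central carbon), and RhCl3·3H2O in ethanol at 80 °C should move the exocyclic double bond into the ring (C7'=C11'), which gives 40.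

2. Step 22 (ketene–alkene cycloaddition). Addition to the hindered E-alkene may be too slow, so that the ketene is lost by dimerisation or by reaction with amine species, or the two faces of C9=C9' may be poorly differentiated. The fallback replaces the ketene by the more electrophilic keteniminium ion; it sets out from 36 (through 37) and comes back at 39. Acid chloride 37 and pyrrolidine give the pyrrolidine amide F15; Tf2O and 2,4,6-collidine in ClCH2CH2Cl (0 → 80 °C) should convert F15 into the keteniminium triflate F16, which should add to C9=C9' in the same sense to give the cyclobutaniminium triflate F17; aqueous NaHCO3 hydrolyses F17 to 39.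

3. Step 14 (Julia–Kocienski union). Addition of the neopentyl sulfonyl anion to the equally hindered aldehyde may be slow, so that the metalated sulfone is consumed by attack on the tetrazole ring of a second molecule. The fallback is the two-stage Julia–Lythgoe olefination, in which the adduct is trapped by acylation and the alkene is released reductively; it sets out from 16 and comes back at 25. PhSSPh and PBu3 convert 16 into the phenyl sulfide F18, molybdate-catalysed H2O2 oxidation gives the phenyl sulfone F19; lithiation (n-BuLi, THF, −78 °C), addition of 23 and quenching of the alkoxide with Ac2O give the β-acetoxy sulfone F20 (diastereomer mixture), and Na/Hg (5% sodium amalgam), Na2HPO4, MeOH/THF, −20 °C should give the E-alkene 25.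

Further compounds
F1 | step 23 | C9' alcohol with buta-2,3-dienyl arm | CC(C)(C)[Si](C)(C)O[C@H]1[C@H]2C[C@H]2[C@@](CO)(C)[C@H]1CC=C=C
F2 | step 23 | C9' aldehyde with buta-2,3-dienyl arm | CC(C)(C)[Si](C)(C)O[C@H]1[C@H]2C[C@H]2[C@@](C=O)(C)[C@H]1CC=C=C
F3 | step 23 | E-alkene with trimethylsilylpropargyl and buta-2,3-dienyl arms | CC(C)(C)[Si](C)(C)O[C@H]1[C@H]2C[C@H]2[C@@](/C=C/[C@@]3(C)[C@@H]4C[C@@H]4[C@H](O[Si](C)(C)C(C)(C)C)[C@@H]3CC=C=C)(C)[C@H]1CC#C[Si](C)(C)C
F4 | step 23 | terminal alkyne of the allenyl series | CC(C)(C)[Si](C)(C)O[C@H]1[C@H]2C[C@H]2[C@@](/C=C/[C@@]3(C)[C@@H]4C[C@@H]4[C@H](O[Si](C)(C)C(C)(C)C)[C@@H]3CC=C=C)(C)[C@H]1CC#C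
F5 | step 23 | methyl 2-ynoate of the allenyl series | CC(C)(C)[Si](C)(C)O[C@H]1[C@H]2C[C@H]2[C@@](/C=C/[C@@]3(C)[C@@H]4C[C@@H]4[C@H](O[Si](C)(C)C(C)(C)C)[C@@H]3CC=C=C)(C)[C@H]1CC#CC(=O)OC
F6 | step 23 | β-keto ester of the allenyl series | CC(C)(C)[Si](C)(C)O[C@H]1[C@H]2C[C@H]2[C@@](/C=C/[C@@]3(C)[C@@H]4C[C@@H]4[C@H](O[Si](C)(C)C(C)(C)C)[C@@H]3CC=C=C)(C)[C@H]1CC(=O)CC(=O)OC
F7 | step 23 | 2-chloro-3-oxo ester of the allenyl series | CC(C)(C)[Si](C)(C)O[C@H]1[C@H]2C[C@H]2[C@@](/C=C/[C@@]3(C)[C@@H]4C[C@@H]4[C@H](O[Si](C)(C)C(C)(C)C)[C@@H]3CC=C=C)(C)[C@H]1CC(=O)C(Cl)C(=O)OC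
F8 | step 23 | 2-(2-bromopropanoyloxy)-3-oxo ester of the allenyl series | CC(C)(C)[Si](C)(C)O[C@H]1[C@H]2C[C@H]2[C@@](/C=C/[C@@]3(C)[C@@H]4C[C@@H]4[C@H](O[Si](C)(C)C(C)(C)C)[C@@H]3CC=C=C)(C)[C@H]1CC(=O)C(OC(=O)C(C)Br)C(=O)OC
F9 | step 23 | butenolide methyl ester of the allenyl series | CC(C)(C)[Si](C)(C)O[C@H]1[C@H]2C[C@H]2[C@@](/C=C/[C@@]3(C)[C@@H]4C[C@@H]4[C@H](O[Si](C)(C)C(C)(C)C)[C@@H]3CC=C=C)(C)[C@H]1CC1=C(C)C(=O)OC1C(=O)OC
F10 | step 23 | butenolide carboxylic acid of the allenyl series | CC(C)(C)[Si](C)(C)O[C@H]1[C@H]2C[C@H]2[C@@](/C=C/[C@@]3(C)[C@@H]4C[C@@H]4[C@H](O[Si](C)(C)C(C)(C)C)[C@@H]3CC=C=C)(C)[C@H]1CC1=C(C)C(=O)OC1C(=O)O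
F11 | step 23 | acid chloride of the allenyl series | CC(C)(C)[Si](C)(C)O[C@H]1[C@H]2C[C@H]2[C@@](/C=C/[C@@]3(C)[C@@H]4C[C@@H]4[C@H](O[Si](C)(C)C(C)(C)C)[C@@H]3CC=C=C)(C)[C@H]1CC1=C(C)C(=O)OC1C(Cl)=O
F12 | step 23 | ketene of the allenyl series | CC(C)(C)[Si](C)(C)O[C@H]1[C@H]2C[C@H]2[C@@](/C=C/[C@@]3(C)[C@@H]4C[C@@H]4[C@H](O[Si](C)(C)C(C)(C)C)[C@@H]3CC=C=C)(C)[C@H]1CC1=C(C)C(=O)OC1=C=O
F13 | step 23 | cyclobutanone with buta-2,3-dienyl arm | CC(C)(C)[Si](C)(C)O[C@H]1[C@H]2C[C@H]2[C@@]2(C)[C@H]1CC1=C(C)C(=O)O[C@]13[C@H]2[C@H](C3=O)[C@@]2(C)[C@@H]4C[C@@H]4[C@H](O[Si](C)(C)C(C)(C)C)[C@@H]2CC=C=C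
F14 | step 23 | cis-fused α-methylene-γ-butyrolactone (bis-TBS ether) | CC(C)(C)[Si](C)(C)O[C@H]1[C@H]2C[C@H]2[C@@]2(C)[C@H]1CC1=C(C)C(=O)O[C@]13[C@H]2[C@H]1[C@@]2(C)[C@@H]4C[C@@H]4[C@H](O[Si](C)(C)C(C)(C)C)[C@@H]2C[C@@H]2C(=C)C(=O)O[C@@]213
F15 | step 22 | pyrrolidine amide of acid 36 | CC(C)(C)[Si](C)(C)O[C@H]1[C@H]2C[C@H]2[C@@](/C=C/[C@@]3(C)[C@@H]4C[C@@H]4[C@H](O[Si](C)(C)C(C)(C)C)[C@@H]3CC#CC)(C)[C@H]1CC1=C(C)C(=O)OC1C(=O)N5CCCC5
F16 | step 22 | keteniminium trifluoromethanesulfonate | CC(C)(C)[Si](C)(C)O[C@H]1[C@H]2C[C@H]2[C@@](/C=C/[C@@]3(C)[C@@H]4C[C@@H]4[C@H](O[Si](C)(C)C(C)(C)C)[C@@H]3CC#CC)(C)[C@H]1CC1=C(C)C(=O)OC1=C=[N+]5CCCC5.[O-]S(=O)(=O)C(F)(F)F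
F17 | step 22 | cyclobutaniminium trifluoromethanesulfonate | CC(C)(C)[Si](C)(C)O[C@H]1[C@H]2C[C@H]2[C@@]2(C)[C@H]1CC1=C(C)C(=O)O[C@]13[C@H]2[C@H](C3=[N+]5CCCC5)[C@@]2(C)[C@@H]4C[C@@H]4[C@H](O[Si](C)(C)C(C)(C)C)[C@@H]2CC#CC.[O-]S(=O)(=O)C(F)(F)F
F18 | step 14 | C9 phenyl sulfide | CC(C)(C)[Si](C)(C)O[C@H]1[C@H]2C[C@H]2[C@@](CSc3ccccc3)(C)[C@H]1CC#C[Si](C)(C)C
F19 | step 14 | C9 phenyl sulfone | CC(C)(C)[Si](C)(C)O[C@H]1[C@H]2C[C@H]2[C@@](CS(=O)(=O)c3ccccc3)(C)[C@H]1CC#C[Si](C)(C)C
F20 | step 14 | β-acetoxy phenyl sulfone (C9/C9' diastereomers) | CC(C)(C)[Si](C)(C)O[C@H]1[C@H]2C[C@H]2[C@@](C(S(=O)(=O)c5ccccc5)C(OC(C)=O)[C@@]3(C)[C@@H]4C[C@@H]4[C@H](O[Si](C)(C)C(C)(C)C)[C@@H]3CC#CC)(C)[C@H]1CC#C[Si](C)(C)C
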